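The triol ring is disconnected at C4–C5 and C1–C6. Its C1–C4 unit (gem-dimethyl C1, carbinol C3) has the skeleton of mesityl oxide, and C5/C6 with C7 that of an enediol ester. A catalytic asymmetric [4+2] annulation of the 2-silyloxydiene of mesityl oxide with a cyclic enediol carbonate ester forms both bonds, three contiguous fully substituted carbons and the cis-5,6-diol in one operation; the dioxolone ring forces the cis relation. The masked C3 ketone is later reduced anti to O5 by internal hydride delivery. The C7 ester is grown to a C15 aldehyde and joined by Wittig reaction to a C25 phosphonium salt carrying the acetylenic (3′R) ring, made from actinol by Sonogashira coupling.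

Key step: step 4

Remark: carotenoid numbering is used for the triol ring (C1 gem-dimethyl carbon, C3 carbinol, C5/C6 diol carbons, C7 first chain carbon). The antipode of the chiral acid catalyst that delivers the (5R,6S) adduct is assumed to be identified in a first screen, both antipodes being accessible.

Step 1
Reactants: 1 mesityl oxide (4-methylpent-3-en-2-one)
Product: 3 tert-butyldimethyl[(4-methylpenta-1,3-dien-2-yl)oxy]silane, via lithium 4-methylpenta-1,3-dien-2-olate 2 (not isolated)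
Conditions: LiN(iPr)2 (LDA), THF, −78 °C; then TBSCl, DMPU, −78 °C → rt
Reagents that add atoms: tert-butyldimethylsilyl chloride, CC(C)(C)[Si](C)(C)Cl
Why: Kinetic deprotonation of the acetyl methyl group gives the cross-conjugated enolate, which is silylated on oxygen (silyl enol ether formation); no stereocentre is formed.

Step 2
Reactants: 4 4-(hydroxymethyl)-5-methyl-1,3-dioxol-2-one
Product: 5 5-methyl-2-oxo-1,3-dioxole-4-carboxylic acid
Conditions: CrO3, H2SO4, acetone/H2O, 0 °C → rt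
Reagents that add atoms: water, O
Why: Jones oxidation should take the primary alcohol through the aldehyde hydrate to the acid, and the enol carbonate ring is stable to acid.

Step 3
Reactants: 5 5-methyl-2-oxo-1,3-dioxole-4-carboxylic acid
Product: 6 methyl 5-methyl-2-oxo-1,3-dioxole-4-carboxylate
Conditions: MeI, KHCO3, DMF, rt
Reagents that add atoms: iodomethane, CI
Why: Carboxylate alkylation (SN2 on MeI) under bicarbonate conditions, which this dioxolone ring tolerates in alkylative esterifications.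

Step 4
Reactants: 3 tert-butyldimethyl[(4-methylpenta-1,3-dien-2-yl)oxy]silane; 6 methyl 5-methyl-2-oxo-1,3-dioxole-4-carboxylate
Product: 7 methyl (3aS,7aR)-6-[(tert-butyldimethylsilyl)oxy]-4,4,7a-trimethyl-2-oxo-3a,4,7,7a-tetrahydro-1,3-benzodioxole-3a-carboxylate
Conditions: chiral imidodiphosphorimidate (IDPi) Brønsted acid with a BINOL-derived backbone and N-triflyl groups (5 mol%), diene in 1.5-fold excess, toluene, −40 → −20 °C; Et3N quench
Reagents that add atoms: none
Why: Proposed new method: the acid protodesilylates one molecule of 3 per molecule of catalyst (which sets free mesityl oxide) to give a silylium–imidodiphosphorimidate ion pair that silylates the ester carbonyl of 6; the CH2 terminus of 3 (C4) then bonds to the ester β-carbon C5 in Mukaiyama–Michael fashion and, within the same ion pair, the developing ketene acetal carbon C6 closes onto the gem-dimethyl terminus C1, a highly asynchronous [4+2] that hands the silyl group on for turnover. The closest known reaction types are the Tf2NH- or AlBr3/AlMe3-promoted Diels–Alder reactions of hindered 2-silyloxydienes with hindered unsaturated carbonyl compounds, which join two quaternary carbons, and the silylium-IDPi-catalysed asymmetric Diels–Alder and Mukaiyama–Michael reactions of α,β-unsaturated methyl esters. The cyclohexene ring is closed as a [4+2] cycloaddition whose second bond forms in a 6-endo-trig (enolexo) Michael mode, while the dioxolone ring is already present. C5 and C6 must come out cis because both bonds form on one face of the planar dioxolone (only the cis-fused bicycle can close), and their absolute configuration (5R,6S) is controlled by the chiral anion that covers one face of the silylated dienophile. The step needs C4 to meet C5 and C1 to meet C6, which the matched polarity secures (nucleophilic CH2 next to the silyloxy carbon, electrophilic ester β-carbon), and an ester offers no competing 1,2-addition; C1 is not stereogenic.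

Step 5
Reactants: 7 methyl (3aS,7aR)-6-[(tert-butyldimethylsilyl)oxy]-4,4,7a-trimethyl-2-oxo-3a,4,7,7a-tetrahydro-1,3-benzodioxole-3a-carboxylate
Product: 8 (3aS,7aR)-6-[(tert-butyldimethylsilyl)oxy]-4,4,7a-trimethyl-2-oxo-3a,4,7,7a-tetrahydro-1,3-benzodioxole-3a-carbaldehyde
Conditions: i-Bu2AlH (1.2 equiv), CH2Cl2, −78 °C; aqueous potassium sodium tartrate work-up
Reagents that add atoms: none
Why: Partial reduction of an α-oxygenated, non-enolisable methyl ester should stop at the aldehyde level at −78 °C, where the cyclic carbonate and the silyl enol ether react more slowly.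

Step 6
Reactants: 8 (3aS,7aR)-6-[(tert-butyldimethylsilyl)oxy]-4,4,7a-trimethyl-2-oxo-3a,4,7,7a-tetrahydro-1,3-benzodioxole-3a-carbaldehyde; 9 ethyl (2E)-4-(diethoxyphosphoryl)-3-methylbut-2-enoate
Product: 11 ethyl (2E,4E)-5-[(3aS,7aR)-6-[(tert-butyldimethylsilyl)oxy]-4,4,7a-trimethyl-2-oxo-3a,4,7,7a-tetrahydro-1,3-benzodioxol-3a-yl]-3-methylpenta-2,4-dienoate, via lithiated phosphonate 10 (not isolated)
Conditions: phosphonate, LiN(SiMe3)2, THF, −78 °C; then aldehyde, −78 → 0 °C
Reagents that add atoms: none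
Why: Horner–Wadsworth–Emmons olefination of the non-enolisable aldehyde with the stabilised allylic phosphonate anion should form C7=C8 with E geometry, the C9=C10 geometry coming from the reagent.

Step 7
Reactants: 11 ethyl (2E,4E)-5-[(3aS,7aR)-6-[(tert-butyldimethylsilyl)oxy]-4,4,7a-trimethyl-2-oxo-3a,4,7,7a-tetrahydro-1,3-benzodioxol-3a-yl]-3-methylpenta-2,4-dienoate
Product: 12 (1S,2R)-4-[(tert-butyldimethylsilyl)oxy]-1-[(1E,3E)-5-hydroxy-3-methylpenta-1,3-dien-1-yl]-2,6,6-trimethylcyclohex-4-ene-1,2-diol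
Conditions: LiAlH4 (excess), THF, −20 → 0 °C; aqueous potassium sodium tartrate work-up
Reagents that add atoms: none
Why: Hydride reduction converts the dienoate to the allylic alcohol and cleaves the cyclic carbonate to the free cis-diol, while the silyl enol ether is inert to hydride and keeps C3 masked until O5 is free.

Step 8
Reactants: 12 (1S,2R)-4-[(tert-butyldimethylsilyl)oxy]-1-[(1E,3E)-5-hydroxy-3-methylpenta-1,3-dien-1-yl]-2,6,6-trimethylcyclohex-4-ene-1,2-diol
Product: 13 (3R,4S)-3,4-dihydroxy-4-[(1E,3E)-5-hydroxy-3-methylpenta-1,3-dien-1-yl]-3,5,5-trimethylcyclohexan-1-one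
Conditions: Bu4NF, AcOH (1:1), THF, −20 → 0 °C
Reagents that add atoms: none
Why: Fluoride removes the silyl group and acetic acid protonates C2 to release the C3 ketone, the buffer keeping the medium too weakly basic for retro-aldol cleavage of the tertiary β-hydroxy ketone.

Step 9
Reactants: 13 (3R,4S)-3,4-dihydroxy-4-[(1E,3E)-5-hydroxy-3-methylpenta-1,3-dien-1-yl]-3,5,5-trimethylcyclohexan-1-one
Product: 14 (1S,2R,4S)-1-[(1E,3E)-5-hydroxy-3-methylpenta-1,3-dien-1-yl]-2,6,6-trimethylcyclohexane-1,2,4-triol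
Conditions: Me4NBH(OAc)3 (excess), MeCN/AcOH, −30 → −20 °C
Reagents that add atoms: none
Why: Evans–Saksena reduction, in which the axial C5 hydroxyl binds the acetoxyborohydride and delivers hydride to the same face of the C3 ketone, so that the new hydroxyl is anti to O5 and O6 (3S), and ketones without a directing hydroxyl are not reduced.

Step 10
Reactants: 14 (1S,2R,4S)-1-[(1E,3E)-5-hydroxy-3-methylpenta-1,3-dien-1-yl]-2,6,6-trimethylcyclohexane-1,2,4-triol
Product: 15 (2E,4E)-3-methyl-5-[(1S,2R,4S)-1,2,4-trihydroxy-2,6,6-trimethylcyclohexyl]penta-2,4-dienal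
Conditions: Cu(MeCN)4OTf (5 mol%), 2,2′-bipyridine, TEMPO, N-methylimidazole, air, MeCN, rt
Reagents that add atoms: none
Why: Copper/nitroxyl aerobic oxidation is selective for the primary allylic alcohol over the secondary C3 and tertiary C5/C6 hydroxyls and should not cleave the diol.

Step 11
Reactants: 16 (4R,6R)-4-hydroxy-2,2,6-trimethylcyclohexan-1-one (actinol)
Product: 17 (4R,6R)-4-[(tert-butyldimethylsilyl)oxy]-2,2,6-trimethylcyclohexan-1-one
Conditions: TBSCl, imidazole, DMF, rt
Reagents that add atoms: tert-butyldimethylsilyl chloride, CC(C)(C)[Si](C)(C)Cl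
Why: Standard silylation of the secondary alcohol so that enolate formation and triflation are clean; the stereocentres are untouched.

Step 12
Reactants: 17 (4R,6R)-4-[(tert-butyldimethylsilyl)oxy]-2,2,6-trimethylcyclohexan-1-one
Product: 19 (4R)-4-[(tert-butyldimethylsilyl)oxy]-2,6,6-trimethylcyclohex-1-en-1-yl trifluoromethanesulfonate, via potassium enolate 18 (not isolated)
Conditions: KN(SiMe3)2, THF, −78 °C; then PhNTf2, −78 → 0 °C
Reagents that add atoms: N-phenylbis(trifluoromethanesulfonimide), O=S(=O)(N(c1ccccc1)S(=O)(=O)C(F)(F)F)C(F)(F)F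
Why: The ketone can enolise only toward C6 (C2 is quaternary), so O-triflation gives a single tetrasubstituted enol triflate; the C6 stereocentre is given up on purpose and C4 is untouched.

Step 13
Reactants: 19 (4R)-4-[(tert-butyldimethylsilyl)oxy]-2,6,6-trimethylcyclohex-1-en-1-yl trifluoromethanesulfonate; 20 (2E)-3-methylpent-2-en-4-yn-1-ol
Product: 21 (2E)-5-[(4R)-4-[(tert-butyldimethylsilyl)oxy]-2,6,6-trimethylcyclohex-1-en-1-yl]-3-methylpent-2-en-4-yn-1-ol
Conditions: Pd(PPh3)4 (5 mol%), CuI (10 mol%), i-Pr2NH, DMF, rt → 50 °C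
Reagents that add atoms: none
Why: Sonogashira coupling of the hindered enol triflate with the terminal alkyne forms the C6′–C7′ bond with the ring alkene and the E enynol geometry retained, the free primary alcohol being tolerated.

Step 14
Reactants: 21 (2E)-5-[(4R)-4-[(tert-butyldimethylsilyl)oxy]-2,6,6-trimethylcyclohex-1-en-1-yl]-3-methylpent-2-en-4-yn-1-ol
Product: 22 [(2E)-5-[(4R)-4-hydroxy-2,6,6-trimethylcyclohex-1-en-1-yl]-3-methylpent-2-en-4-yn-1-yl]triphenylphosphonium bromide
Conditions: PPh3·HBr, MeOH, rt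
Reagents that add atoms: triphenylphosphine hydrobromide, Br.c1ccc(cc1)P(c1ccccc1)c1ccccc1
Why: Acid-mediated SN1-type substitution of the allylic alcohol by PPh3 at the unhindered terminus gives the Wittig salt, and the acidic methanol should remove the silyl ether in the same operation.

Step 15
Reactants: 22 [(2E)-5-[(4R)-4-hydroxy-2,6,6-trimethylcyclohex-1-en-1-yl]-3-methylpent-2-en-4-yn-1-yl]triphenylphosphonium bromide; 23 (2E,4E,6E)-2,7-dimethylocta-2,4,6-trienedial
Product: 24 (2E,4E,6E,8E,10E)-13-[(4R)-4-hydroxy-2,6,6-trimethylcyclohex-1-en-1-yl]-2,7,11-trimethyltrideca-2,4,6,8,10-pentaen-12-ynal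
Conditions: dialdehyde in threefold excess, NaOMe, MeOH/CH2Cl2, 0 °C → rt; then EtOAc, 60 °C (Z → E at the new bond)
Reagents that add atoms: none
Why: Wittig olefination with an excess of the symmetrical dialdehyde should give the mono-adduct, the hindered Z isomer at the new C11′=C12′ bond relaxing to E on brief warming, with iodine avoided so that the 9′E geometry next to the alkyne is kept.

Step 16
Reactants: 24 (2E,4E,6E,8E,10E)-13-[(4R)-4-hydroxy-2,6,6-trimethylcyclohex-1-en-1-yl]-2,7,11-trimethyltrideca-2,4,6,8,10-pentaen-12-ynal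
Product: 25 (2E,4E,6E,8E,10E)-13-[(4R)-4-hydroxy-2,6,6-trimethylcyclohex-1-en-1-yl]-2,7,11-trimethyltrideca-2,4,6,8,10-pentaen-12-yn-1-ol
Conditions: NaBH4, MeOH/THF, 0 °C
Reagents that add atoms: none
Why: 1,2-Reduction of the polyenal gives the allylic alcohol without touching the polyene or the alkyne.

Step 17
Reactants: 25 (2E,4E,6E,8E,10E)-13-[(4R)-4-hydroxy-2,6,6-trimethylcyclohex-1-en-1-yl]-2,7,11-trimethyltrideca-2,4,6,8,10-pentaen-12-yn-1-ol
Product: 26 [(2E,4E,6E,8E,10E)-13-[(4R)-4-hydroxy-2,6,6-trimethylcyclohex-1-en-1-yl]-2,7,11-trimethyltrideca-2,4,6,8,10-pentaen-12-yn-1-yl]triphenylphosphonium bromide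
Conditions: PPh3·HBr, MeOH/CH2Cl2, rt
Reagents that add atoms: triphenylphosphine hydrobromide, Br.c1ccc(cc1)P(c1ccccc1)c1ccccc1
Why: Acid-mediated substitution of the polyenyl alcohol by PPh3 at the terminal carbon is the standard route to retinoid-type Wittig salts.

Step 18
Reactants: 15 (2E,4E)-3-methyl-5-[(1S,2R,4S)-1,2,4-trihydroxy-2,6,6-trimethylcyclohexyl]penta-2,4-dienal; 26 [(2E,4E,6E,8E,10E)-13-[(4R)-4-hydroxy-2,6,6-trimethylcyclohex-1-en-1-yl]-2,7,11-trimethyltrideca-2,4,6,8,10-pentaen-12-yn-1-yl]triphenylphosphonium bromide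
Product: 27 (3S,5R,6S,3′R)-7′,8′-didehydro-5,6-dihydro-β,β-carotene-3,5,6,3′-tetrol (the target)
Conditions: NaOMe, MeOH/CH2Cl2, rt; then EtOH, 60 °C (Z → E at the new bond)
Reagents that add atoms: none
Why: Wittig olefination forms C11=C12 and completes the C40 chain under conditions that tolerate the free hydroxyls of both partners, the new bond relaxing to E on brief warming and all four stereocentres being carried unchanged from 15 and 26.

Compound list
1 | mesityl oxide (4-methylpent-3-en-2-one) | CC(C)=CC(C)=O | starting material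
2 | lithium 4-methylpenta-1,3-dien-2-olate | [Li+].[O-]C(=C)C=C(C)C | intermediate
3 | tert-butyldimethyl[(4-methylpenta-1,3-dien-2-yl)oxy]silane | C=C(O[Si](C)(C)C(C)(C)C)C=C(C)C | intermediate
4 | 4-(hydroxymethyl)-5-methyl-1,3-dioxol-2-one | CC1=C(CO)OC(=O)O1 | starting material
5 | 5-methyl-2-oxo-1,3-dioxole-4-carboxylic acid | CC1=C(C(=O)O)OC(=O)O1 | intermediate
6 | methyl 5-methyl-2-oxo-1,3-dioxole-4-carboxylate | COC(=O)C1=C(C)OC(=O)O1 | intermediate
7 | methyl (3aS,7aR)-6-[(tert-butyldimethylsilyl)oxy]-4,4,7a-trimethyl-2-oxo-3a,4,7,7a-tetrahydro-1,3-benzodioxole-3a-carboxylate | COC(=O)[C@@]12OC(=O)O[C@]1(C)CC(O[Si](C)(C)C(C)(C)C)=CC2(C)C | intermediate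
8 | (3aS,7aR)-6-[(tert-butyldimethylsilyl)oxy]-4,4,7a-trimethyl-2-oxo-3a,4,7,7a-tetrahydro-1,3-benzodioxole-3a-carbaldehyde | O=C[C@@]12OC(=O)O[C@]1(C)CC(O[Si](C)(C)C(C)(C)C)=CC2(C)C | intermediate
9 | ethyl (2E)-4-(diethoxyphosphoryl)-3-methylbut-2-enoate | CCOC(=O)/C=C(\C)CP(=O)(OCC)OCC | starting material
10 | lithium salt of 9 (lithiated at the carbon next to phosphorus) | [Li+].CCOC(=O)/C=C(\C)[CH-]P(=O)(OCC)OCC | intermediate
11 | ethyl (2E,4E)-5-[(3aS,7aR)-6-[(tert-butyldimethylsilyl)oxy]-4,4,7a-trimethyl-2-oxo-3a,4,7,7a-tetrahydro-1,3-benzodioxol-3a-yl]-3-methylpenta-2,4-dienoate | CCOC(=O)/C=C(C)/C=C/[C@@]12OC(=O)O[C@]1(C)CC(O[Si](C)(C)C(C)(C)C)=CC2(C)C | intermediate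
12 | (1S,2R)-4-[(tert-butyldimethylsilyl)oxy]-1-[(1E,3E)-5-hydroxy-3-methylpenta-1,3-dien-1-yl]-2,6,6-trimethylcyclohex-4-ene-1,2-diol | OC/C=C(C)/C=C/[C@@]1(O)[C@](C)(O)CC(O[Si](C)(C)C(C)(C)C)=CC1(C)C | intermediate
13 | (3R,4S)-3,4-dihydroxy-4-[(1E,3E)-5-hydroxy-3-methylpenta-1,3-dien-1-yl]-3,5,5-trimethylcyclohexan-1-one | OC/C=C(C)/C=C/[C@@]1(O)[C@](C)(O)CC(=O)CC1(C)C | intermediate
14 | (1S,2R,4S)-1-[(1E,3E)-5-hydroxy-3-methylpenta-1,3-dien-1-yl]-2,6,6-trimethylcyclohexane-1,2,4-triol | OC/C=C(C)/C=C/[C@@]1(O)[C@](C)(O)C[C@@H](O)CC1(C)C | intermediate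
15 | (2E,4E)-3-methyl-5-[(1S,2R,4S)-1,2,4-trihydroxy-2,6,6-trimethylcyclohexyl]penta-2,4-dienal | O=C/C=C(C)/C=C/[C@@]1(O)[C@](C)(O)C[C@@H](O)CC1(C)C | intermediate
16 | (4R,6R)-4-hydroxy-2,2,6-trimethylcyclohexan-1-one (actinol) | O=C1C(C)(C)C[C@H](O)C[C@H]1C | starting material
17 | (4R,6R)-4-[(tert-butyldimethylsilyl)oxy]-2,2,6-trimethylcyclohexan-1-one | O=C1C(C)(C)C[C@H](O[Si](C)(C)C(C)(C)C)C[C@H]1C | intermediate
18 | potassium (4R)-4-[(tert-butyldimethylsilyl)oxy]-2,6,6-trimethylcyclohex-1-en-1-olate | CC1=C([O-])C(C)(C)C[C@H](O[Si](C)(C)C(C)(C)C)C1.[K+] | intermediate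
19 | (4R)-4-[(tert-butyldimethylsilyl)oxy]-2,6,6-trimethylcyclohex-1-en-1-yl trifluoromethanesulfonate | CC1=C(OS(=O)(=O)C(F)(F)F)C(C)(C)C[C@H](O[Si](C)(C)C(C)(C)C)C1 | intermediate
20 | (2E)-3-methylpent-2-en-4-yn-1-ol | C#C/C(C)=C/CO | starting material
21 | (2E)-5-[(4R)-4-[(tert-butyldimethylsilyl)oxy]-2,6,6-trimethylcyclohex-1-en-1-yl]-3-methylpent-2-en-4-yn-1-ol | CC1=C(C#C/C(C)=C/CO)C(C)(C)C[C@H](O[Si](C)(C)C(C)(C)C)C1 | intermediate
22 | [(2E)-5-[(4R)-4-hydroxy-2,6,6-trimethylcyclohex-1-en-1-yl]-3-methylpent-2-en-4-yn-1-yl]triphenylphosphonium bromide | CC1=C(C#C/C(C)=C/C[P+](c2ccccc2)(c2ccccc2)c2ccccc2)C(C)(C)C[C@H](O)C1.[Br-] | intermediate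
23 | (2E,4E,6E)-2,7-dimethylocta-2,4,6-trienedial | O=C/C(C)=C/C=C/C=C(C)/C=O | starting material
24 | (2E,4E,6E,8E,10E)-13-[(4R)-4-hydroxy-2,6,6-trimethylcyclohex-1-en-1-yl]-2,7,11-trimethyltrideca-2,4,6,8,10-pentaen-12-ynal | CC1=C(C#C/C(C)=C/C=C/C(C)=C/C=C/C=C(C)/C=O)C(C)(C)C[C@H](O)C1 | intermediate
25 | (2E,4E,6E,8E,10E)-13-[(4R)-4-hydroxy-2,6,6-trimethylcyclohex-1-en-1-yl]-2,7,11-trimethyltrideca-2,4,6,8,10-pentaen-12-yn-1-ol | CC1=C(C#C/C(C)=C/C=C/C(C)=C/C=C/C=C(C)/CO)C(C)(C)C[C@H](O)C1 | intermediate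
26 | [(2E,4E,6E,8E,10E)-13-[(4R)-4-hydroxy-2,6,6-trimethylcyclohex-1-en-1-yl]-2,7,11-trimethyltrideca-2,4,6,8,10-pentaen-12-yn-1-yl]triphenylphosphonium bromide | CC1=C(C#C/C(C)=C/C=C/C(C)=C/C=C/C=C(C)/C[P+](c2ccccc2)(c2ccccc2)c2ccccc2)C(C)(C)C[C@H](O)C1.[Br-] | intermediate
27 | (3S,5R,6S,3′R)-7′,8′-didehydro-5,6-dihydro-β,β-carotene-3,5,6,3′-tetrol | CC1=C(C#C/C(C)=C/C=C/C(C)=C/C=C/C=C(C)/C=C/C=C(C)/C=C/[C@]2(O)C(C)(C)C[C@H](O)C[C@@]2(C)O)C(C)(C)C[C@H](O)C1 | target

Total step count: 18. Longest linear sequence: 10 steps (4 → 5 → 6 → 7 → 8 → 11 → 12 → 13 → 14 → 15 → 27).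

Steps most likely to fail

1. Step 4. The silylium ion pair may fail to turn over with so hindered a diene and a tetrasubstituted dienophile, the C5 carbonate oxygen may be expelled before the ring closes, or the chiral anion may discriminate the two faces poorly. The fallback is an auxiliary-controlled Lewis acid Diels–Alder reaction. It sets out from acid 5, which oxalyl chloride and catalytic DMF convert to 5-methyl-2-oxo-1,3-dioxole-4-carbonyl chloride F1. 8-Phenylmenthol (the enantiomer that furnishes the (3aS,7aR) adduct) and pyridine then give 5-methyl-2-(2-phenylpropan-2-yl)cyclohexyl 5-methyl-2-oxo-1,3-dioxole-4-carboxylate F2. F2 and diene 3 are combined with the mixed Lewis acid AlBr3/AlMe3 in toluene/CH2Cl2 at low temperature to give 5-methyl-2-(2-phenylpropan-2-yl)cyclohexyl (3aS,7aR)-6-[(tert-butyldimethylsilyl)oxy]-4,4,7a-trimethyl-2-oxo-3a,4,7,7a-tetrahydro-1,3-benzodioxole-3a-carboxylate F3, separated from its diastereomer by chromatography or crystallisation, so that the auxiliary also serves as a resolving handle. i-Bu2AlH at −78 °C then releases the auxiliary and the route is rejoined at aldehyde 8.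

2. Step 5. The hydride may over-reduce the neopentyl ester to the alcohol or attack the cyclic carbonate. The fallback reaches the aldehyde by a neutral reduction of a thioester and again sets out from acid 5. EDC, catalytic DMAP and EtSH give S-ethyl 5-methyl-2-oxo-1,3-dioxole-4-carbothioate F4. The [4+2] of step 4 (or its AlBr3/AlMe3 variant) with diene 3 gives S-ethyl (3aS,7aR)-6-[(tert-butyldimethylsilyl)oxy]-4,4,7a-trimethyl-2-oxo-3a,4,7,7a-tetrahydro-1,3-benzodioxole-3a-carbothioate F5. Fukuyama reduction (Et3SiH, palladium on carbon, acetone, rt) then returns to aldehyde 8.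

3. Step 8. Once the enol ether is cleaved the tertiary β-hydroxy ketone may open by retro-aldol cleavage of C4–C5 or lose water, and the subsequent anti delivery then has no substrate. The fallback sets C3 while O5 is still tied in the carbonate and sets out from dienoate 11. Bu4NF/AcOH gives ethyl (2E,4E)-3-methyl-5-[(3aS,7aR)-4,4,7a-trimethyl-2,6-dioxohexahydro-1,3-benzodioxol-3a-yl]penta-2,4-dienoate F6. LiBH(s-Bu)3 in THF at −78 °C attacks from the less hindered equatorial side to give ethyl (2E,4E)-5-[(3aS,6R,7aR)-6-hydroxy-4,4,7a-trimethyl-2-oxohexahydro-1,3-benzodioxol-3a-yl]-3-methylpenta-2,4-dienoate F7, the axial alcohol. Mitsunobu inversion (PPh3, DIAD, PhCO2H) gives ethyl (2E,4E)-5-[(3aS,6S,7aR)-6-(benzoyloxy)-4,4,7a-trimethyl-2-oxohexahydro-1,3-benzodioxol-3a-yl]-3-methylpenta-2,4-dienoate F8. LiAlH4 then cleaves benzoate, carbonate and ethyl ester together and the route is rejoined at tetraol 14.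

Further compounds
F1 | step 4 | 5-methyl-2-oxo-1,3-dioxole-4-carbonyl chloride | CC1=C(C(=O)Cl)OC(=O)O1
F2 | step 4 | 5-methyl-2-(2-phenylpropan-2-yl)cyclohexyl 5-methyl-2-oxo-1,3-dioxole-4-carboxylate (the 8-phenylmenthyl group, a single enantiomer, is drawn without stereodescriptors here and in F3) | CC(C)(c1ccccc1)C1CCC(C)CC1OC(=O)C1=C(C)OC(=O)O1
F3 | step 4 | 5-methyl-2-(2-phenylpropan-2-yl)cyclohexyl (3aS,7aR)-6-[(tert-butyldimethylsilyl)oxy]-4,4,7a-trimethyl-2-oxo-3a,4,7,7a-tetrahydro-1,3-benzodioxole-3a-carboxylate | CC(C)(c1ccccc1)C1CCC(C)CC1OC(=O)[C@@]12OC(=O)O[C@]1(C)CC(O[Si](C)(C)C(C)(C)C)=CC2(C)C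
F4 | step 5 | S-ethyl 5-methyl-2-oxo-1,3-dioxole-4-carbothioate | CCSC(=O)C1=C(C)OC(=O)O1
F5 | step 5 | S-ethyl (3aS,7aR)-6-[(tert-butyldimethylsilyl)oxy]-4,4,7a-trimethyl-2-oxo-3a,4,7,7a-tetrahydro-1,3-benzodioxole-3a-carbothioate | CCSC(=O)[C@@]12OC(=O)O[C@]1(C)CC(O[Si](C)(C)C(C)(C)C)=CC2(C)C
F6 | step 8 | ethyl (2E,4E)-3-methyl-5-[(3aS,7aR)-4,4,7a-trimethyl-2,6-dioxohexahydro-1,3-benzodioxol-3a-yl]penta-2,4-dienoate | CCOC(=O)/C=C(C)/C=C/[C@@]12OC(=O)O[C@]1(C)CC(=O)CC2(C)C
F7 | step 8 | ethyl (2E,4E)-5-[(3aS,6R,7aR)-6-hydroxy-4,4,7a-trimethyl-2-oxohexahydro-1,3-benzodioxol-3a-yl]-3-methylpenta-2,4-dienoate | CCOC(=O)/C=C(C)/C=C/[C@@]12OC(=O)O[C@]1(C)C[C@H](O)CC2(C)C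
F8 | step 8 | ethyl (2E,4E)-5-[(3aS,6S,7aR)-6-(benzoyloxy)-4,4,7a-trimethyl-2-oxohexahydro-1,3-benzodioxol-3a-yl]-3-methylpenta-2,4-dienoate | CCOC(=O)/C=C(C)/C=C/[C@@]12OC(=O)O[C@]1(C)C[C@@H](OC(=O)c3ccccc3)CC2(C)C
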